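**Plan**

- Retrosynthetic cuts, in this order: the two benzyl ethers on the enol and phenol oxygens; the C3 carbinol of the chromane back to a ketone; the pyran ring at the C4–C4a bond (benzylic CH2 to arene carbon), which leaves an aryl ether ArO–CMe2–C≡CH; the lactone C2–CH2Ar bond (benzylation of a butenolide anion); the butenolide into methyl 4-hydroxyphenylpyruvate and methyl glyoxylate.
- Forward: the lactone ring arises first by aldol addition–lactonization, then O-benzylation, then the quaternary carbon by benzylation with a bromide that already carries the propargyl ether. The pyran ring closes last by gold-catalyzed alkyne oxidation with arene C–H cyclization, followed by ketone reduction and hydrogenolysis.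
- Enabling feature: the chromane oxygen O1 is para to the benzylic CH2 on the benzene ring, so its two ortho carbons are equivalent. C3 of the pyran ring bears oxygen exactly where the internal alkyne carbon of an O1–C2(Me)2–C≡CH ether becomes C=O on oxygen transfer. C2 is quaternary (gem-dimethyl), which favors closure and blocks enolization on that flank.
- Stereochemistry: C2 of the lactone (R) from ion pairing with a chiral ammonium cation in the benzylation; C3 of the chromane (R) from an (S)-oxazaborolidine-controlled borane reduction. The two centers are remote and are set independently.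

Key step: step 8

Assumption: in step 7 one antipode of the ammonium salt is taken to leave the Si face of C2 of the furanolate open; both antipodes are commercial, so the antipode would be fixed by one analytical run without any other change to the route.

**Step 1**
Reactants: 1 4-hydroxyphenylpyruvic acid
Product: 2 methyl 3-(4-hydroxyphenyl)-2-oxopropanoate (drawn as the keto form, present largely as the enol)
Conditions: MeOH, H2SO4 (cat.), 40 °C
Reagents that add atoms: methanol, CO
Why: Fischer esterification of the carboxyl group; the largely enolized keto group and the phenol should not react.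

**Step 2**
Reactants: 2 methyl 3-(4-hydroxyphenyl)-2-oxopropanoate, 3 methyl glyoxylate
Product: 5 methyl 4-hydroxy-3-(4-hydroxyphenyl)-5-oxo-2,5-dihydrofuran-2-carboxylate (racemic), via open-chain aldol adduct 4 (not isolated)
Conditions: Et3N (1.2 equiv), THF, 0 °C to rt; then 1 M HCl
Reagents that add atoms: none
Why: The arylpyruvate enolate adds to the non-enolizable, more electrophilic aldehyde of 3 (crossed aldol addition) and the new hydroxyl closes the five-membered lactone on the alpha-keto ester with loss of methanol, the usual isotetronic acid synthesis; C2 is formed racemic and becomes planar again in step 7.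

**Step 3**
Reactants: 5 methyl 4-hydroxy-3-(4-hydroxyphenyl)-5-oxo-2,5-dihydrofuran-2-carboxylate
Product: 6 methyl 4-(benzyloxy)-3-[4-(benzyloxy)phenyl]-5-oxo-2,5-dihydrofuran-2-carboxylate (racemic)
Conditions: BnOH (2.1 equiv), PPh3, DIAD, THF, 0 °C to rt
Reagents that add atoms: benzyl alcohol, OCc1ccccc1
Why: Mitsunobu etherification of the two acidic hydroxyls (enol and conjugated phenol) under neutral conditions, chosen so that no carbanion is generated at the acidic C2–H during protection.

**Step 4**
Reactants: 7 4-hydroxybenzaldehyde, 8 3-chloro-3-methylbut-1-yne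
Product: 9 4-[(2-methylbut-3-yn-2-yl)oxy]benzaldehyde
Conditions: CuCl2·2H2O (1 mol%), DBU, MeCN, 0 °C
Reagents that add atoms: none
Why: Copper-catalyzed propargylic substitution, in which the copper acetylide of 8 ionizes to a copper allenylidene that the phenoxide attacks at the tertiary carbon, giving the 1,1-dimethylpropargyl aryl ether and not the allenyl ether.

**Step 5**
Reactants: 9 4-[(2-methylbut-3-yn-2-yl)oxy]benzaldehyde
Product: 10 {4-[(2-methylbut-3-yn-2-yl)oxy]phenyl}methanol
Conditions: NaBH4, MeOH, 0 °C
Reagents that add atoms: none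
Why: Hydride reduction of the aldehyde, to which the alkyne and the tertiary ether are inert.

**Step 6**
Reactants: 10 {4-[(2-methylbut-3-yn-2-yl)oxy]phenyl}methanol
Product: 11 1-(bromomethyl)-4-[(2-methylbut-3-yn-2-yl)oxy]benzene
Conditions: CBr4, PPh3, CH2Cl2, 0 °C
Reagents that add atoms: carbon tetrabromide, BrC(Br)(Br)Br
Why: Appel reaction under neutral conditions, chosen because the acid-labile tertiary propargylic aryl ether would not tolerate HBr; the electron-rich benzylic bromide is used without storage.

**Step 7**
Reactants: 6 methyl 4-(benzyloxy)-3-[4-(benzyloxy)phenyl]-5-oxo-2,5-dihydrofuran-2-carboxylate, 11 1-(bromomethyl)-4-[(2-methylbut-3-yn-2-yl)oxy]benzene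
Product: 12 methyl (2R)-4-(benzyloxy)-3-[4-(benzyloxy)phenyl]-2-({4-[(2-methylbut-3-yn-2-yl)oxy]phenyl}methyl)-5-oxo-2,5-dihydrofuran-2-carboxylate
Conditions: 3,4,5-trifluorophenyl-NAS bromide (homochiral N-spiro bis-binaphthyl ammonium bromide, 2 mol%, as the single antipode that gives 12), K2CO3 (powdered), toluene, −20 °C
Reagents that add atoms: none
Why: Proposed new method: K2CO3 removes the C2–H of 6 (alpha to the ester and vinylogous to the lactone carbonyl) to give a planar 2-oxidofuran, the chiral ammonium cation carries it into toluene as a tight ion pair that shields one face, and the soft benzylic bromide alkylates C2 (the carbon that bears the ester and whose alkylation restores the conjugated butenolide) on the open Si face to give the (R) quaternary center; the closest known reaction type is the asymmetric phase-transfer benzylation of cyclic beta-keto esters and 3-substituted oxindoles to quaternary centers.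

**Step 8**
Reactants: 12 methyl (2R)-4-(benzyloxy)-3-[4-(benzyloxy)phenyl]-2-({4-[(2-methylbut-3-yn-2-yl)oxy]phenyl}methyl)-5-oxo-2,5-dihydrofuran-2-carboxylate
Product: 13 methyl (2R)-4-(benzyloxy)-3-[4-(benzyloxy)phenyl]-2-[(2,2-dimethyl-3-oxo-3,4-dihydro-2H-chromen-6-yl)methyl]-5-oxo-2,5-dihydrofuran-2-carboxylate
Conditions: (Me4tBuXPhos)AuNTf2 (5 mol%), 3,5-dichloropyridine N-oxide (2.5 equiv), 1,2-dichloroethane, rt
Reagents that add atoms: 3,5-dichloropyridine N-oxide, [O-][n+]1cc(Cl)cc(Cl)c1
Why: The cationic monovalent gold complex activates the terminal alkyne, the N-oxide oxygen adds to the internal alkyne carbon and N–O cleavage leaves an alpha-oxo gold carbene at the terminal carbon, which an ortho carbon of the aryl ether attacks; rearomatization and protodeauration give the 2,2-dimethylchroman-3-one and return the catalyst. The closest known reaction type is the gold-catalyzed oxidative cyclization of aryl propargyl ethers to chroman-3-ones with pyridine N-oxides. The pyran ring closes by C–C bond formation between C4 and C4a, a 6-exo attack of the arene on the carbene carbon in the manner of a Friedel–Crafts alkylation, helped by the gem-dimethyl group at C2. No stereocenter is formed, since C3 emerges as a ketone that is reduced under reagent control in step 9, and the quaternary lactone carbon has no acidic hydrogen and is untouched. The step needs oxygen transfer to outrun direct hydroarylation of the alkyne, and the carbene to be captured by the arene before a second oxidation; an excess of an unhindered N-oxide at high concentration serves the first, the bulky biaryl phosphine and the six-membered geometry the second. Site selectivity is secured by the substrate, because the two carbons ortho to the ether oxygen are equivalent in the para-disubstituted ring and the other arenes can only react intermolecularly.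

**Step 9**
Reactants: 13 methyl (2R)-4-(benzyloxy)-3-[4-(benzyloxy)phenyl]-2-[(2,2-dimethyl-3-oxo-3,4-dihydro-2H-chromen-6-yl)methyl]-5-oxo-2,5-dihydrofuran-2-carboxylate
Product: 14 methyl (2R)-4-(benzyloxy)-3-[4-(benzyloxy)phenyl]-2-{[(3R)-3-hydroxy-2,2-dimethyl-3,4-dihydro-2H-chromen-6-yl]methyl}-5-oxo-2,5-dihydrofuran-2-carboxylate
Conditions: (S)-2-methyl-CBS-oxazaborolidine (20 mol%), BH3·SMe2, THF, −20 °C; then MeOH
Reagents that add atoms: none
Why: Corey–Bakshi–Shibata reduction, in which the ketone binds the ring boron with the quaternary C2 flank as the large group and the benzylic CH2 as the small one, so that the (S) catalyst should deliver hydride to the face that gives the (3R) carbinol (the same sense as acetophenone to (R)-1-phenylethanol), while ester and lactone are not reduced by borane at this temperature.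

**Step 10**
Reactants: 14 methyl (2R)-4-(benzyloxy)-3-[4-(benzyloxy)phenyl]-2-{[(3R)-3-hydroxy-2,2-dimethyl-3,4-dihydro-2H-chromen-6-yl]methyl}-5-oxo-2,5-dihydrofuran-2-carboxylate
Product: 15 methyl (2R)-4-hydroxy-2-{[(3R)-3-hydroxy-2,2-dimethyl-3,4-dihydro-2H-chromen-6-yl]methyl}-3-(4-hydroxyphenyl)-5-oxo-2,5-dihydrofuran-2-carboxylate (CNP0275739.3)
Conditions: H2 (1 atm), 10% Pd/C, EtOAc, rt
Reagents that add atoms: none
Why: Hydrogenolysis of the enol and phenol benzyl ethers; the tetrasubstituted conjugated enol double bond, the quaternary C–O bond of the lactone and the chromanol should survive at 1 atm and short contact time.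

**Compound list**

1 | 4-hydroxyphenylpyruvic acid | OC(=O)C(=O)Cc1ccc(O)cc1 | starting material
2 | methyl 3-(4-hydroxyphenyl)-2-oxopropanoate | COC(=O)C(=O)Cc1ccc(O)cc1 | intermediate
3 | methyl glyoxylate | COC(=O)C=O | starting material
4 | dimethyl 2-hydroxy-3-(4-hydroxyphenyl)-4-oxopentanedioate (aldol adduct, mixture of stereoisomers, not isolated) | COC(=O)C(O)C(c1ccc(O)cc1)C(=O)C(=O)OC | intermediate
5 | methyl 4-hydroxy-3-(4-hydroxyphenyl)-5-oxo-2,5-dihydrofuran-2-carboxylate (racemic) | COC(=O)C1OC(=O)C(O)=C1c1ccc(O)cc1 | intermediate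
6 | methyl 4-(benzyloxy)-3-[4-(benzyloxy)phenyl]-5-oxo-2,5-dihydrofuran-2-carboxylate (racemic) | COC(=O)C1OC(=O)C(OCc2ccccc2)=C1c1ccc(OCc2ccccc2)cc1 | intermediate
7 | 4-hydroxybenzaldehyde | O=Cc1ccc(O)cc1 | starting material
8 | 3-chloro-3-methylbut-1-yne | CC(C)(Cl)C#C | starting material
9 | 4-[(2-methylbut-3-yn-2-yl)oxy]benzaldehyde | CC(C)(C#C)Oc1ccc(C=O)cc1 | intermediate
10 | {4-[(2-methylbut-3-yn-2-yl)oxy]phenyl}methanol | CC(C)(C#C)Oc1ccc(CO)cc1 | intermediate
11 | 1-(bromomethyl)-4-[(2-methylbut-3-yn-2-yl)oxy]benzene | CC(C)(C#C)Oc1ccc(CBr)cc1 | intermediate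
12 | methyl (2R)-4-(benzyloxy)-3-[4-(benzyloxy)phenyl]-2-({4-[(2-methylbut-3-yn-2-yl)oxy]phenyl}methyl)-5-oxo-2,5-dihydrofuran-2-carboxylate | COC(=O)[C@]1(Cc2ccc(OC(C)(C)C#C)cc2)OC(=O)C(OCc2ccccc2)=C1c1ccc(OCc2ccccc2)cc1 | intermediate
13 | methyl (2R)-4-(benzyloxy)-3-[4-(benzyloxy)phenyl]-2-[(2,2-dimethyl-3-oxo-3,4-dihydro-2H-chromen-6-yl)methyl]-5-oxo-2,5-dihydrofuran-2-carboxylate | COC(=O)[C@]1(Cc2ccc3c(c2)CC(=O)C(C)(C)O3)OC(=O)C(OCc2ccccc2)=C1c1ccc(OCc2ccccc2)cc1 | intermediate
14 | methyl (2R)-4-(benzyloxy)-3-[4-(benzyloxy)phenyl]-2-{[(3R)-3-hydroxy-2,2-dimethyl-3,4-dihydro-2H-chromen-6-yl]methyl}-5-oxo-2,5-dihydrofuran-2-carboxylate | COC(=O)[C@]1(Cc2ccc3c(c2)C[C@@H](O)C(C)(C)O3)OC(=O)C(OCc2ccccc2)=C1c1ccc(OCc2ccccc2)cc1 | intermediate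
15 | methyl (2R)-4-hydroxy-2-{[(3R)-3-hydroxy-2,2-dimethyl-3,4-dihydro-2H-chromen-6-yl]methyl}-3-(4-hydroxyphenyl)-5-oxo-2,5-dihydrofuran-2-carboxylate | COC(=O)[C@]1(Cc2ccc3c(c2)C[C@@H](O)C(C)(C)O3)OC(=O)C(O)=C1c1ccc(O)cc1 | target

**Step count and risks**

Total step count: 10. Longest linear sequence: 7 steps (steps 1, 2, 3, 7, 8, 9, 10; the branch of steps 4, 5, 6 joins at step 7).

Steps most likely to fail:

Step 7 (bears the label). The flat, delocalized furanolate may pair only loosely with the ammonium cation, so that enantiofacial discrimination is poor; alkylation may also stray to the oxygen-bearing carbon C4 or to oxygen. The fallback uses known chemistry and sets out from 6 and 11: benzylation without asymmetric induction (Bu4NBr cat., K2CO3, toluene, rt) should give the racemic benzylation product F1. This is resolved by preparative chromatography on a chiral stationary phase (amylose tris(3,5-dimethylphenylcarbamate)); the (R) enantiomer is 12, where the route is rejoined.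

Step 8. Direct gold-catalyzed hydroarylation of the alkyne, which the gem-dimethyl group accelerates, may outrun oxygen transfer, or the carbene may be oxidized a second time before the arene captures it. The fallback sets out from 12 and accepts the hydroarylation outcome. Heating in xylenes at 140 °C (propargyl Claisen rearrangement, [1,5]-hydrogen shift, oxa-6π electrocyclization) should give the 2,2-dimethyl-2H-chromene F2. Jacobsen epoxidation with the (R,R)-N,N'-bis(3,5-di-tert-butylsalicylidene)-1,2-cyclohexanediamine manganese chloride complex [(R,R)-(salen)MnCl], NaOCl and 4-phenylpyridine N-oxide in CH2Cl2 at 0 °C should give the (3R,4R)-epoxide F3. Hydrogenolysis (H2, 10% Pd/C, EtOAc) should cleave the benzylic C4–O bond of the epoxide with retention at C3 and remove both benzyl ethers in the same operation, so the route is rejoined at 15.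

Step 9. Facial discrimination between the quaternary C2 flank and the benzylic CH2 flank may be insufficient, or the ring oxygen may complex borane and open an uncatalyzed pathway, which would erode the configurational purity at C3. The fallback sets out from 13 and moves stereocontrol from reduction to epoxidation. NaBH4 in MeOH at 0 °C should give the C3-epimeric alcohols F4. Dehydration with methyl N-(triethylammoniosulfonyl)carbamate (Burgess dehydration, toluene, 60 °C) can only eliminate toward C4 and should give chromene F2. This is taken through epoxide F3 and hydrogenolysis as described for step 8 and comes back to the route at 15.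

**Further compounds**

F1 | step 7 | methyl 4-(benzyloxy)-3-[4-(benzyloxy)phenyl]-2-({4-[(2-methylbut-3-yn-2-yl)oxy]phenyl}methyl)-5-oxo-2,5-dihydrofuran-2-carboxylate (racemic) | COC(=O)C1(Cc2ccc(OC(C)(C)C#C)cc2)OC(=O)C(OCc2ccccc2)=C1c1ccc(OCc2ccccc2)cc1
F2 | step 8 | methyl (2R)-4-(benzyloxy)-3-[4-(benzyloxy)phenyl]-2-[(2,2-dimethyl-2H-chromen-6-yl)methyl]-5-oxo-2,5-dihydrofuran-2-carboxylate | COC(=O)[C@]1(Cc2ccc3c(c2)C=CC(C)(C)O3)OC(=O)C(OCc2ccccc2)=C1c1ccc(OCc2ccccc2)cc1
F3 | step 8 | methyl (2R)-4-(benzyloxy)-3-[4-(benzyloxy)phenyl]-2-{[(3R,4R)-3,4-epoxy-2,2-dimethyl-3,4-dihydro-2H-chromen-6-yl]methyl}-5-oxo-2,5-dihydrofuran-2-carboxylate | COC(=O)[C@]1(Cc2ccc3c(c2)[C@H]4O[C@H]4C(C)(C)O3)OC(=O)C(OCc2ccccc2)=C1c1ccc(OCc2ccccc2)cc1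
F4 | step 9 | methyl (2R)-4-(benzyloxy)-3-[4-(benzyloxy)phenyl]-2-[(3-hydroxy-2,2-dimethyl-3,4-dihydro-2H-chromen-6-yl)methyl]-5-oxo-2,5-dihydrofuran-2-carboxylate (mixture of C3 epimers) | COC(=O)[C@]1(Cc2ccc3c(c2)CC(O)C(C)(C)O3)OC(=O)C(OCc2ccccc2)=C1c1ccc(OCc2ccccc2)cc1
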